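The cycloheptane is numbered C1 (carbinol carbon with the crotonoyl group), C2 (CHMe), C3 (ketone), C4 (CH2), C5/C6 (lactone fusion) and C7 (CH–O-isovaleryl). It is cut at C3–C4 and C7–C1 into furan (C4–C7 plus the C7 oxygen) and a three-carbon vinylcarbenoid (C1–C3). Rhodium-catalysed cyclopropanation of furan by methyl 2-diazo-3-methylbut-3-enoate and Cope rearrangement of the cis-divinylcyclopropane form both bonds in one operation and give an 8-oxabicyclo[3.2.1]octadiene. The step exploits the 1,4-relation of C4 and C7 across the seven-membered ring: the furan oxygen remains as the C7 ester oxygen, while its bond to C4, alpha to the later C3 ketone, is cut reductively.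

Key step: step 2

Remark 1: in monocyclic names the target numbering above is used; β is the face of the seven-membered ring that carries the C7 oxygen, α the opposite face.
Remark 2 (assumption): C2 is alpha to the C3 ketone and epimerisable; the target configuration (methyl α, trans to the crotonoyl group on C1) is taken to be the thermodynamically favoured one and is set by equilibration in step 18.
Remark 3 (assumption): Rh2(S-DOSP)4, dirhodium tetrakis[(S)-N-(4-dodecylphenylsulfonyl)prolinate], is taken to give the (1S,5S) antipode 5; if the sense of induction on furan is the opposite, the enantiomeric catalyst Rh2(R-DOSP)4 is used. Rh2(cap)4 is dirhodium tetrakis(caprolactamate).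

Step 1
Reactants: 1 methyl 3-methylbut-3-enoate
Product: 2 methyl 2-diazo-3-methylbut-3-enoate
Conditions: p-ABSA, DBU, MeCN, 0 °C
Reagents that add atoms: 4-acetamidobenzenesulfonyl azide (p-ABSA), CC(=O)Nc1ccc(cc1)S(=O)(=O)N=[N+]=[N-]
Why: Regitz-type diazo transfer to the allylic alpha-methylene of the beta,gamma-unsaturated ester, which DBU deprotonates; no stereocentre is formed.

Step 2
Reactants: 2 methyl 2-diazo-3-methylbut-3-enoate; 3 furan
Product: 5 methyl (1S,5S)-3-methyl-8-oxabicyclo[3.2.1]octa-2,6-diene-2-carboxylate, via cis-divinylcyclopropane 4 (not isolated)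
Conditions: Rh2(S-DOSP)4 (1 mol %), furan (5 equiv), hexane, −40 °C to rt
Reagents that add atoms: none
Why: The rhodium-bound donor/acceptor vinylcarbenoid cyclopropanates the 2,3-bond of furan with the isopropenyl group cis to the dihydrofuran ring, and the cis-divinylcyclopropane 4 then undergoes a boat-type [3,3] Cope rearrangement below room temperature, so that the carbenoid carbon (target C1) ends bonded to one furan alpha-carbon (C7) and the vinyl CH2 (target C3) to the other (C4). The closest known reaction type is the tandem cyclopropanation/Cope ([4+3]) reaction of vinyldiazoacetates with furans and dienes. The three-membered ring closes by concerted carbene addition, the seven-membered ring closes in the sigmatropic step with release of cyclopropane strain, and the oxygen bridge is the furan oxygen itself. The two new stereocentres are the bridgeheads (target C7 and C4); their relative configuration is fixed by the bridge and their absolute configuration by the face of furan that the chiral prolinate catalyst selects in the cyclopropanation. The step needs cyclopropanation to win over ring-opening of furan to trienes, which unsubstituted furan in excess and a hydrocarbon solvent favour; regiochemistry is no issue because furan is symmetrical.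

Step 3
Reactants: 5 methyl (1S,5S)-3-methyl-8-oxabicyclo[3.2.1]octa-2,6-diene-2-carboxylate
Product: 6 methyl (1S,5R)-3-methyl-4-oxo-8-oxabicyclo[3.2.1]octa-2,6-diene-2-carboxylate
Conditions: Rh2(cap)4 (1 mol %), t-BuOOH (70% aq., 5 equiv), K2CO3, CH2Cl2, rt
Reagents that add atoms: tert-butyl hydroperoxide, CC(C)(C)OO
Why: Allylic oxidation by tert-butylperoxyl radicals at the only non-bridgehead allylic CH2 (gamma to the ester, target C3) gives the 4-oxo-enoate; no stereocentre changes.

Step 4
Reactants: 6 methyl (1S,5R)-3-methyl-4-oxo-8-oxabicyclo[3.2.1]octa-2,6-diene-2-carboxylate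
Product: 7 methyl (1S,5R)-3-methyl-4-oxo-8-oxabicyclo[3.2.1]oct-6-ene-2-carboxylate (ester on C2 trans and methyl on C3 cis to the bridging oxygen; both equatorial)
Conditions: Zn dust, AcOH, 60 °C
Reagents that add atoms: none
Why: Zinc/acetic acid reduction of the ene-dione-type 4-oxo-enoate saturates only the electron-poor C2=C3 bond; protonation at C2 from the open face and acid-mediated enolisation at C3 leave both substituents equatorial.

Step 5
Reactants: 7 methyl (1S,5R)-3-methyl-4-oxo-8-oxabicyclo[3.2.1]oct-6-ene-2-carboxylate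
Product: 8 methyl 7β-hydroxy-2β-methyl-3-oxocyclohept-5-ene-1α-carboxylate
Conditions: SmI2 (2.5 equiv), THF–MeOH, −78 °C
Reagents that add atoms: none
Why: SmI2 reductive cleavage of an alpha-alkoxy ketone: the ketyl expels the bridging oxygen from the alpha-carbon (target C4), so the bridge opens with the oxygen kept on C7 and C4 becoming CH2, without touching C1, C2 or C7.

Step 6
Reactants: 8 methyl 7β-hydroxy-2β-methyl-3-oxocyclohept-5-ene-1α-carboxylate
Product: 9 methyl 7β-(tert-butyldimethylsilyloxy)-2β-methyl-3-oxocyclohept-5-ene-1α-carboxylate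
Conditions: TBSCl, imidazole, DMF, rt
Reagents that add atoms: tert-butyldimethylsilyl chloride, CC(C)(C)[Si](C)(C)Cl
Why: Silyl ether formation on the secondary allylic alcohol under weakly basic conditions that do not move the beta,gamma-double bond into conjugation.

Step 7
Reactants: 9 methyl 7β-(tert-butyldimethylsilyloxy)-2β-methyl-3-oxocyclohept-5-ene-1α-carboxylate
Product: 10 methyl 7β-(tert-butyldimethylsilyloxy)-3,3-ethylenedioxy-2β-methylcyclohept-5-ene-1α-carboxylate
Conditions: TMSOCH2CH2OTMS, TMSOTf (cat.), CH2Cl2, −78 to −20 °C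
Reagents that add atoms: 1,2-bis(trimethylsilyloxy)ethane, C[Si](C)(C)OCCO[Si](C)(C)C
Why: Acid-catalysed ketalisation at low temperature masks the ketone for the enolate and hydride steps; the beta,gamma-alkene stays in place because its ketal is the stable isomer.

Step 8
Reactants: 10 methyl 7β-(tert-butyldimethylsilyloxy)-3,3-ethylenedioxy-2β-methylcyclohept-5-ene-1α-carboxylate
Product: 11 methyl 7β-(tert-butyldimethylsilyloxy)-3,3-ethylenedioxy-1α-hydroxy-2β-methylcyclohept-5-ene-1β-carboxylate
Conditions: KN(SiMe3)2, THF, −78 °C; then 2-(phenylsulfonyl)-3-phenyloxaziridine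
Reagents that add atoms: 2-(phenylsulfonyl)-3-phenyloxaziridine, O=S(=O)(c1ccccc1)N1OC1c1ccccc1
Why: Electrophilic hydroxylation of the potassium ester enolate by the N-sulfonyloxaziridine; the reagent enters from the α face, anti to the C7 silyloxy and C2 methyl groups that both sit on the β face, which sets C1 (OH α, ester β).

Step 9
Reactants: 11 methyl 7β-(tert-butyldimethylsilyloxy)-3,3-ethylenedioxy-1α-hydroxy-2β-methylcyclohept-5-ene-1β-carboxylate
Product: 12 7β-(tert-butyldimethylsilyloxy)-3,3-ethylenedioxy-1α-hydroxy-2β-methylcyclohept-5-ene-1β-carbaldehyde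
Conditions: i-Bu2AlH (2.2 equiv), CH2Cl2, −78 °C
Reagents that add atoms: none
Why: Partial reduction of the alpha-alkoxy ester by i-Bu2AlH, whose chelated aluminium acetal survives at −78 °C and gives the aldehyde on work-up.

Step 10
Reactants: 12 7β-(tert-butyldimethylsilyloxy)-3,3-ethylenedioxy-1α-hydroxy-2β-methylcyclohept-5-ene-1β-carbaldehyde
Product: 13 7β-(tert-butyldimethylsilyloxy)-3,3-ethylenedioxy-1β-(1-hydroxybut-2-yn-1-yl)-2β-methylcyclohept-5-en-1α-ol (carbinol epimers)
Conditions: CH3C≡CMgBr (3 equiv), THF, −78 to 0 °C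
Reagents that add atoms: 1-propynylmagnesium bromide, CC#C[Mg]Br
Why: Grignard 1,2-addition of the alkynyl nucleophile to the aldehyde; the new carbinol centre forms as a mixture and is erased by oxidation in step 20.

Step 11
Reactants: 13 7β-(tert-butyldimethylsilyloxy)-3,3-ethylenedioxy-1β-(1-hydroxybut-2-yn-1-yl)-2β-methylcyclohept-5-en-1α-ol
Product: 14 isopropylidene acetal of 13 (spiro-dioxolane at C1: C1α–O and the side-chain carbinol O bridged by CMe2)
Conditions: Me2C(OMe)2, PPTS, CH2Cl2, rt
Reagents that add atoms: 2,2-dimethoxypropane, COC(C)(C)OC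
Why: Acid-catalysed trans-ketalisation forms the isopropylidene acetal of the 1,2-diol, which hides both hydroxyl groups in the ketene and enolate steps.

Step 12
Reactants: 14 isopropylidene acetal of 13
Product: 15 α-face cis-fused 2,2-dichlorocyclobutanone of 14 (C=O on C6 and CCl2 on C5)
Conditions: Cl3CCOCl, Zn–Cu couple, POCl3, Et2O, rt
Reagents that add atoms: trichloroacetyl chloride, ClC(Cl)(Cl)C(Cl)=O
Why: [2+2] cycloaddition of dichloroketene (made in situ) to the cis-alkene, suprafacial on the alkene and therefore cis-fused, from the α face anti to the C7 silyl ether; the carbonyl carbon bonds to C6 because the developing positive charge prefers C5, the carbon remote from the C7–O bond.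

Step 13
Reactants: 15 α-face cis-fused 2,2-dichlorocyclobutanone
Product: 16 α-face cis-fused cyclobutanone (C=O on C6 and CH2 on C5)
Conditions: Zn, NH4Cl, MeOH, rt
Reagents that add atoms: none
Why: Zinc-mediated reductive dechlorination of the alpha,alpha-dichloroketone under near-neutral conditions that spare the acetals.

Step 14
Reactants: 16 α-face cis-fused cyclobutanone
Product: 17 cis-fused γ-lactone (C6α–O–C(=O)–CH2–C5α) bearing the 7β-silyl ether and the 3,3-ethylenedioxy and C1 acetonide/butynyl groups
Conditions: mCPBA, NaHCO3, CH2Cl2, 0 °C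
Reagents that add atoms: 3-chloroperoxybenzoic acid, OOC(=O)c1cccc(Cl)c1
Why: Baeyer–Villiger oxidation of the strained cyclobutanone with retentive migration of the secondary C6 in preference to the CH2 group, which places the lactone oxygen on C6 (α) and completes the cis-fused γ-lactone.

Step 15
Reactants: 17 cis-fused γ-lactone
Product: 20 α-methylene-γ-lactone (exocyclic CH2 on the lactone α-carbon; otherwise as 17), via Mannich base 18 (not isolated), via methiodide 19 (not isolated)
Conditions: LiN(i-Pr)2, THF, −78 °C; CH2=NMe2+ I−; then MeI, MeOH; then NaHCO3 (aq.)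
Reagents that add atoms: dimethyl(methylene)ammonium iodide, C=[N+](C)C.[I-]
Why: Mannich alkylation of the lactone lithium enolate (the only acidic C–H in 17), N-methylation and Hofmann-type elimination give the exocyclic methylene; no ring stereocentre is affected.

Step 16
Reactants: 20 α-methylene-γ-lactone silyl ether
Product: 21 7β-alcohol of 20
Conditions: Bu4NF, AcOH, THF, 0 °C to rt
Reagents that add atoms: none
Why: Fluoride-induced desilylation, buffered with acetic acid so that no free alkoxide adds to the α-methylene lactone.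

Step 17
Reactants: 21 7β-alcohol
Product: 22 7β-(3-methylbutanoyloxy) derivative of 21
Conditions: 3-methylbutanoyl chloride, pyridine, DMAP (cat.), CH2Cl2, rt
Reagents that add atoms: 3-methylbutanoyl chloride, CC(C)CC(Cl)=O
Why: DMAP-catalysed O-acylation of the only free hydroxyl group.

Step 18
Reactants: 22 7β-(3-methylbutanoyloxy) ketal acetonide
Product: 23 3-keto-1α-hydroxy-1β-(1-hydroxybut-2-yn-1-yl)-2α-methyl compound (lactone and C7 ester as in the target)
Conditions: 1 M HCl (aq.), THF, 40 °C
Reagents that add atoms: water, O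
Why: Acid-catalysed hydrolysis of the dioxolane and the isopropylidene acetal; the freed C3 ketone lets C2 equilibrate through its enol to the epimer with methyl trans to the bulky C1 side chain (α).

Step 19
Reactants: 23 keto diol with the but-2-ynyl carbinol side chain
Product: 24 (Z)-1-hydroxybut-2-en-1-yl analogue of 23
Conditions: H2 (1 atm), Pd/CaCO3 poisoned with Pb(OAc)2, quinoline, EtOAc, rt
Reagents that add atoms: none
Why: Syn semi-hydrogenation on lead-poisoned palladium converts the alkyne into the (Z)-alkene, the alkyne binding far more strongly than the exocyclic alkene of the lactone.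

Step 20
Reactants: 24 (Z)-allylic diol
Product: 25 target CNP0283951.2
Conditions: DMP (Dess–Martin periodinane), NaHCO3, CH2Cl2, 0 °C
Reagents that add atoms: none
Why: Hypervalent-iodine oxidation of the secondary allylic alcohol under buffered conditions gives the (Z)-enone without isomerisation and leaves the tertiary alcohol alone.

Compound list
1 | methyl 3-methylbut-3-enoate | COC(=O)CC(C)=C | starting material
2 | methyl 2-diazo-3-methylbut-3-enoate | COC(=O)C(=[N+]=[N-])C(C)=C | intermediate
3 | furan | c1ccoc1 | starting material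
4 | methyl 6-(prop-1-en-2-yl)-2-oxabicyclo[3.1.0]hex-3-ene-6-carboxylate, isopropenyl cis to the dihydrofuran ring (not isolated) | COC(=O)[C@@]1(C(C)=C)[C@@H]2C=CO[C@H]12 | intermediate
5 | methyl (1S,5S)-3-methyl-8-oxabicyclo[3.2.1]octa-2,6-diene-2-carboxylate | C1=C[C@@H]2CC(C)=C(C(=O)OC)[C@H]1O2 | intermediate
6 | methyl (1S,5R)-3-methyl-4-oxo-8-oxabicyclo[3.2.1]octa-2,6-diene-2-carboxylate | C1=C[C@@H]2C(=O)C(C)=C(C(=O)OC)[C@H]1O2 | intermediate
7 | methyl (1S,5R)-3-methyl-4-oxo-8-oxabicyclo[3.2.1]oct-6-ene-2-carboxylate, 2-ester trans and 3-methyl cis to the bridging oxygen | C1=C[C@@H]2C(=O)[C@@H](C)[C@H](C(=O)OC)[C@H]1O2 | intermediate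
8 | methyl 7β-hydroxy-2β-methyl-3-oxocyclohept-5-ene-1α-carboxylate | C1=CCC(=O)[C@@H](C)[C@H](C(=O)OC)[C@H]1O | intermediate
9 | methyl 7β-(tert-butyldimethylsilyloxy)-2β-methyl-3-oxocyclohept-5-ene-1α-carboxylate | C1=CCC(=O)[C@@H](C)[C@H](C(=O)OC)[C@H]1O[Si](C)(C)C(C)(C)C | intermediate
10 | methyl 7β-(tert-butyldimethylsilyloxy)-3,3-ethylenedioxy-2β-methylcyclohept-5-ene-1α-carboxylate | C1=CCC2(OCCO2)[C@@H](C)[C@H](C(=O)OC)[C@H]1O[Si](C)(C)C(C)(C)C | intermediate
11 | methyl 7β-(tert-butyldimethylsilyloxy)-3,3-ethylenedioxy-1α-hydroxy-2β-methylcyclohept-5-ene-1β-carboxylate | C1=CCC2(OCCO2)[C@@H](C)[C@@](O)(C(=O)OC)[C@H]1O[Si](C)(C)C(C)(C)C | intermediate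
12 | 7β-(tert-butyldimethylsilyloxy)-3,3-ethylenedioxy-1α-hydroxy-2β-methylcyclohept-5-ene-1β-carbaldehyde | C1=CCC2(OCCO2)[C@@H](C)[C@@](O)(C=O)[C@H]1O[Si](C)(C)C(C)(C)C | intermediate
13 | 7β-(tert-butyldimethylsilyloxy)-3,3-ethylenedioxy-1β-(1-hydroxybut-2-yn-1-yl)-2β-methylcyclohept-5-en-1α-ol, carbinol epimers | C1=CCC2(OCCO2)[C@@H](C)[C@@](O)(C(O)C#CC)[C@H]1O[Si](C)(C)C(C)(C)C | intermediate
14 | isopropylidene acetal of 13 (spiro-dioxolane at C1, oxygen α, propynyl-bearing carbon β) | C1=CCC2(OCCO2)[C@@H](C)[C@]3(OC(C)(C)OC3C#CC)[C@H]1O[Si](C)(C)C(C)(C)C | intermediate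
15 | α-face cis-fused 2,2-dichlorocyclobutanone of 14 (C=O on C6, CCl2 on C5) | O=C1C(Cl)(Cl)[C@@H]2CC3(OCCO3)[C@@H](C)[C@]4(OC(C)(C)OC4C#CC)[C@@H](O[Si](C)(C)C(C)(C)C)[C@H]12 | intermediate
16 | α-face cis-fused cyclobutanone (C=O on C6, CH2 on C5) | O=C1C[C@@H]2CC3(OCCO3)[C@@H](C)[C@]4(OC(C)(C)OC4C#CC)[C@@H](O[Si](C)(C)C(C)(C)C)[C@H]12 | intermediate
17 | cis-fused γ-lactone (C6α–O–C(=O)–CH2–C5α), 7β-silyl ether, ketal, acetonide, alkyne | O=C1C[C@@H]2CC3(OCCO3)[C@@H](C)[C@]4(OC(C)(C)OC4C#CC)[C@@H](O[Si](C)(C)C(C)(C)C)[C@@H]2O1 | intermediate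
18 | α-(dimethylaminomethyl) lactone, Mannich base of 17 (not isolated) | O=C1C(CN(C)C)[C@@H]2CC3(OCCO3)[C@@H](C)[C@]4(OC(C)(C)OC4C#CC)[C@@H](O[Si](C)(C)C(C)(C)C)[C@@H]2O1 | intermediate
19 | trimethylammonium iodide of 18 (not isolated) | O=C1C(C[N+](C)(C)C)[C@@H]2CC3(OCCO3)[C@@H](C)[C@]4(OC(C)(C)OC4C#CC)[C@@H](O[Si](C)(C)C(C)(C)C)[C@@H]2O1.[I-] | intermediate
20 | α-methylene-γ-lactone, 7β-silyl ether, ketal, acetonide, alkyne | C=C1C(=O)O[C@@H]2[C@H]1CC3(OCCO3)[C@@H](C)[C@]4(OC(C)(C)OC4C#CC)[C@H]2O[Si](C)(C)C(C)(C)C | intermediate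
21 | 7β-alcohol of 20 | C=C1C(=O)O[C@@H]2[C@H]1CC3(OCCO3)[C@@H](C)[C@]4(OC(C)(C)OC4C#CC)[C@H]2O | intermediate
22 | 7β-(3-methylbutanoyloxy) derivative of 21 | C=C1C(=O)O[C@@H]2[C@H]1CC3(OCCO3)[C@@H](C)[C@]4(OC(C)(C)OC4C#CC)[C@H]2OC(=O)CC(C)C | intermediate
23 | 3-keto-1α-hydroxy-1β-(1-hydroxybut-2-yn-1-yl)-2α-methyl compound with the target lactone and C7 ester | C=C1C(=O)O[C@@H]2[C@H]1CC(=O)[C@H](C)[C@@](O)(C(O)C#CC)[C@H]2OC(=O)CC(C)C | intermediate
24 | (Z)-1-hydroxybut-2-en-1-yl analogue of 23 | C=C1C(=O)O[C@@H]2[C@H]1CC(=O)[C@H](C)[C@@](O)(C(O)/C=C\C)[C@H]2OC(=O)CC(C)C | intermediate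
25 | CNP0283951.2 | C=C1C(=O)O[C@@H]2[C@H]1CC(=O)[C@H](C)[C@@](O)(C(=O)/C=C\C)[C@H]2OC(=O)CC(C)C | target

Total step count: 20. Longest linear sequence: 20 steps (from 1).

Steps most likely to fail

Step 8. The ester enolate may expel the C7 silyloxy group by beta-elimination, or the oxidant may not discriminate the faces well enough. Fallback: the oxygen is introduced at the aldehyde oxidation level without a free enolate. Starting from 10, reduction with i-Bu2AlH (−78 °C) gives 7β-(tert-butyldimethylsilyloxy)-3,3-ethylenedioxy-2β-methylcyclohept-5-ene-1α-carbaldehyde F1. Soft enolisation with TMSOTf/Et3N turns it into the exocyclic trimethylsilyl enol ether F2. Rubottom oxidation with dimethyldioxirane from the α face and mild acid work-up gives hydroxy aldehyde 12, where the route continues with step 10.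

Step 12. Dichloroketene may also add to the alkyne, the regiochemistry may be lower than expected, and zinc chloride may attack the acetals. Fallback: a radical lactone annulation. Starting from 14, atom-transfer addition of ethyl iodoacetate (Et3B, air, CH2Cl2) should place CH2CO2Et on C5 from the α face and iodine trans on C6, giving ethyl 2-(6β-iodocyclohept-5α-yl)acetate derivative F3. Heating (toluene, 110 °C, or AgOTf) closes the lactone by displacement of iodide with inversion at C6 and gives 17 directly, where the route continues with step 15.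

Step 18. The acid may dehydrate the tertiary beta-hydroxy ketone or cleave the isovalerate, and equilibration at C2 may be slow. Fallback: the end game is reordered so that the acid step is run before the ester is present. Starting from 20, AcOH/H2O/THF (50 °C) removes both acetals, keeps the silyl ether and equilibrates C2, giving the 7β-silyloxy keto diol F4. Semi-hydrogenation as in step 19 gives the (Z)-allylic diol F5, and DMP oxidation gives the (Z)-enone silyl ether F6. HF·pyridine frees the 7β-alcohol F7, and acylation with 3-methylbutanoic anhydride and Sc(OTf)3 (cat.) gives 25.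

Further compounds
F1 | step 8 | 7β-(tert-butyldimethylsilyloxy)-3,3-ethylenedioxy-2β-methylcyclohept-5-ene-1α-carbaldehyde | C1=CCC2(OCCO2)[C@@H](C)[C@H](C=O)[C@H]1O[Si](C)(C)C(C)(C)C
F2 | step 8 | exocyclic trimethylsilyl enol ether of F1 | C1=CCC2(OCCO2)[C@@H](C)C(=CO[Si](C)(C)C)[C@H]1O[Si](C)(C)C(C)(C)C
F3 | step 12 | ethyl 2-(6β-iodocyclohept-5α-yl)acetate derivative of 14 | CCOC(=O)C[C@@H]1CC2(OCCO2)[C@@H](C)[C@]3(OC(C)(C)OC3C#CC)[C@@H](O[Si](C)(C)C(C)(C)C)[C@H]1I
F4 | step 18 | 7β-silyloxy keto diol (alkyne, 2α-methyl) | C=C1C(=O)O[C@@H]2[C@H]1CC(=O)[C@H](C)[C@@](O)(C(O)C#CC)[C@H]2O[Si](C)(C)C(C)(C)C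
F5 | step 18 | 7β-silyloxy (Z)-allylic diol | C=C1C(=O)O[C@@H]2[C@H]1CC(=O)[C@H](C)[C@@](O)(C(O)/C=C\C)[C@H]2O[Si](C)(C)C(C)(C)C
F6 | step 18 | 7β-silyloxy (Z)-enone | C=C1C(=O)O[C@@H]2[C@H]1CC(=O)[C@H](C)[C@@](O)(C(=O)/C=C\C)[C@H]2O[Si](C)(C)C(C)(C)C
F7 | step 18 | 7β-hydroxy (Z)-enone (target without the isovaleryl group) | C=C1C(=O)O[C@@H]2[C@H]1CC(=O)[C@H](C)[C@@](O)(C(=O)/C=C\C)[C@H]2O
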